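**Design of a synthesis of CNP0298167.2 (compound 39) through a macrolactone-to-carbocycle Ireland–Claisen rearrangement**

Ring atoms are numbered C1–C14: C1 bears the carbinol carbon C15, C4 and C12 bear methyl groups, C8 bears CH2OH.

## The problem

Compound 39 is a 14-membered carbocycle with a 2-hydroxy-6-methylhept-5-en-2-yl side chain on C1. The ring holds three trisubstituted alkenes that all differ: C3=C4 is Z, C7=C8 carries CH2OH with C6 and C9 cis (E by the sequence rule), and C11=C12 is E. They are insulated from each other by CH2CH2 units, so each geometry must come from its own stereospecific reaction. The only stereocentres, C1 (R) and C15 (R), are adjacent. C15 can set C1 if both come from one trisubstituted epoxide opened with inversion at the future C1, but neither can influence the remote alkenes. The ring has no heteroatom and no handle at C13/C14, C5/C6 or C9/C10, so a direct carbon–carbon macrocyclisation has to pay the full entropic price. The sensitive groups are the tertiary C15 alcohol (ionises in acid, and closes a γ-lactone onto any acyl carbon attached to C14), the primary allylic alcohol, the Z alkene (radical or acid isomerisation) and the 1,5-diene arrays (transannular cyclisation). The enabling feature is the array C14–C13–C12(CH3)=C11. With a carboxyl group on C14 it is a γ,δ-unsaturated acid, the product of an ester-enolate Claisen rearrangement whose ester oxygen sat on C11. Because C14 is a bare CH2 in 39, that carboxyl can be removed afterwards. The ester that links a C14 acetic acid arm to a C11 carbinol is itself a 14-membered lactone, so the ring can be closed at oxygen and converted into the carbocycle in a unimolecular step.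

## Retrosynthesis

**39 ⇐ 38 ⇐ 36.** The two O–Si bonds are cut last, and a carboxyl group is added to C14 of bis-silyl ether 38 to give acid 36. The carboxyl carbon is the only atom foreign to the target. Its radical removal also erases the C14 centre, so nothing about its configuration has to be controlled. The forward order must be decarboxylation before desilylation, because a free C15 hydroxyl would lactonise onto the C14 carboxyl.

**36 ⇐ 33.** The C13–C14 bond is cut and C11 is reconnected to the carboxyl oxygen, which gives lactone 33 with an isopropenyl group on C11. Neighbouring cuts (C12–C13 by cross-coupling, C6–C7 or C1–C14 by carbanion alkylation) all close the ring by an intramolecular reaction of two remote ends at high dilution. This cut forms the C–C bond inside a ring that already exists and creates the E C11=C12 alkene in the same event. The precursor has lost one alkene geometry and carries a C11 centre whose configuration does not matter. The forward step needs clean enolisation at C14 (the only α-position) and a chair transition state.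

**33 ⇐ 31 ⇐ 29 + 30.** The ester C–O bond is cut to seco acid 31, then the C11–C12 bond to aldehyde acid 29 and isopropenylmagnesium bromide 30. Lactonisation of a hydroxy acid is the most dependable way to make a 14-membered ring. The Grignard addition needs no stereocontrol because both C11 epimers converge later.

**29 ⇐ 28 ⇐ 27 ⇐ 25 ⇐ 23.** These are oxidation-state changes only. The C11 aldehyde comes from a p-methoxybenzyl ether (removed oxidatively next to two silyl ethers), and the acetic acid arm comes from a vinyl group on C1 by hydroboration and oxidation. A vinyl group is inert to every earlier step and is the only monosubstituted alkene in 23, so it can be addressed selectively.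

**23 ⇐ 6 + 20.** The C2–C3 bond is cut between an sp3 carbon (iodide 6) and the Z alkenyl iodide 20. An sp3–sp2 Negishi coupling keeps the alkene geometry and joins two fragments of similar size. A Wittig construction of C3=C4 would have to create the Z trisubstituted alkene at the coupling stage with poor control.

**6 ⇐ 5 ⇐ 4 ⇐ 2 + 3 ⇐ 1.** The C1–C14 bond is cut to epoxy alcohol 2 and vinylmagnesium bromide 3. Both stereocentres of 39 then come from a single asymmetric epoxidation of nerol 1. The Z geometry of nerol, with attack at C2 under inversion, gives the required (1R,15R) relationship. The primary hydroxyl of diol 4 becomes the C2 iodide (5) and the tertiary hydroxyl is capped as its triethylsilyl ether (6).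

**20 ⇐ 19 ⇐ 18 ⇐ 17 + 10; 17 ⇐ 16 ⇐ 11 + 12; 10 ⇐ 9 + 8 ⇐ 7.** The C7=C8 alkene is cut by a Horner–Wadsworth–Emmons disconnection to aldehyde 17 and phosphonate 10. The E enoate places C6 cis to C9, as the target requires, and its ester carbon becomes the CH2OH group. Aldehyde 17 comes from acetal 16. Acetal 16 is made by syn addition of the organocopper reagent from bromide 11 across propyne 12, which fixes the Z geometry of C3=C4. Phosphonate 10 is triethyl phosphonoacetate 9 alkylated with iodide 8, which is made from alcohol 7.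

## Roads not taken

**Alternative 1:** The cut is C6–C7, combined with an oxygen transposition. The open-chain precursor A1 carries a primary iodide at C6 and a phenyl sulfoxide on C7 next to an exocyclic methylene on C8. In the forward key step LDA lithiates C7, the anion displaces the iodide and closes the ring, and P(OMe)3 then drives the [2,3] sulfoxide–sulfenate shift that creates C7=C8 and its CH2OH, giving A2.
- Merits: ring closure and the hydroxymethyl alkene arrive together, no foreign carbon is carried, the primary alcohol never needs protection, and A2 is one deprotection from the target. In these respects it is shorter than the chosen plan, which needs a lactonisation, a rearrangement and a decarboxylation for the same ground.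
- Weak points: the closure is an SN2 reaction of an ambident allyl anion at high dilution, where γ-alkylation, elimination of the iodide and oligomerisation compete. The geometry at C7=C8 depends on a sulfenate transition state inside the new ring, where the open-chain preference need not hold. A1 must already contain the E C11=C12 alkene, which has to be made separately.
- Comparison: the chosen plan offers a ring closure at oxygen, a C–C bond formed unimolecularly, and the C11=C12 geometry created by the key step itself.

**Alternative 2:** The cut is C1–C14. The precursor A3 ends in a phenyl sulfone at C14 and carries the C1–C15 epoxide. In the forward key step n-BuLi forms the sulfonyl carbanion, which opens the epoxide at C1 with inversion, closes the ring and frees the C15 alkoxide to give A4. Reductive desulfonylation and desilylation follow.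
- Merits: C1 is set in the ring-forming event from the same kind of epoxide used here. There is no lactonisation and no tertiary-alcohol protection, and the activating group leaves in one step. In stereochemical economy and step count this road is at least as good as the chosen one.
- Weak points: the SN2 carbon is flanked by a fully substituted epoxide carbon and must be reached by a bulky secondary carbanion in a 14-membered transition state, while base-induced isomerisation of the epoxide to an allylic alcohol competes. The epoxide must also survive the whole chain assembly.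
- Comparison: the chosen plan opens the same epoxide at the outset with a small vinyl nucleophile in excess, so the ring closure does not depend on that hindered displacement.

**Alternative 3:** The cut is C12–C13. The precursor A5 has a vinyl group on C1 and an (E)-alkenyl iodide at C12. In the forward key step 9-BBN adds to the vinyl group and the C13 alkylborane couples intramolecularly under PdCl2(dppf), Ph3As and Cs2CO3, giving A6, which is identical in structure with 38.
- Merits: no foreign carbon, and three steps fewer after the common vinyl-bearing intermediate (23 of the chosen route holds the same C1 vinyl group). On step count this road is better.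
- Weak points: the (E)-2-iodo-2-alkene at C11/C12 must be made geometrically pure. The usual entry, hydrometalation of a 2-alkyne, would have to distinguish the alkyne from the C1 vinyl group and its two carbons from each other, and the iodo-ylide olefination of a C11 aldehyde gives the opposite geometry. The closure is again an end-to-end C–C macrocyclisation at high dilution, with protodeboronation and oligomerisation as competitors.
- Comparison: the chosen plan obtains the E alkene from a stereorandom Grignard adduct and closes the ring by lactonisation.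

Key step: step 19

Remark: C11 in 31–34 and the carboxyl-bearing ring carbon in 35–37 are carried as mixtures of both configurations and are written without descriptor in the SMILES. The ketene acetal geometry of 34 is also left open.

## Route

Step 1
Reactants: 1 nerol
Product: 2 [(2S,3R)-3-methyl-3-(4-methylpent-3-en-1-yl)oxiran-2-yl]methanol
Conditions: Ti(OiPr)4 (10 mol %), L-(+)-diethyl tartrate (12 mol %), t-BuOOH, 4 Å molecular sieves, CH2Cl2, −20 °C
Reagents that add atoms: tert-butyl hydroperoxide, CC(C)(C)OO
Why: Sharpless asymmetric epoxidation; the allylic hydroxyl binds titanium so only the 2,3-alkene reacts, and the L-(+)-tartrate ligand selects the face that sets both epoxide carbons as 2S,3R (the future C1 and C15).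

Step 2
Reactants: 2; 3 vinylmagnesium bromide
Product: 4 (2R,3R)-2-ethenyl-3,7-dimethyloct-6-ene-1,3-diol
Conditions: CH2=CHMgBr (4 equiv), CuI (0.2 equiv), THF/Et2O, −30 → 0 °C; aq. NH4Cl
Reagents that add atoms: none
Why: Copper-catalysed SN2 opening of a 2,3-epoxy alcohol; the fully substituted C3 is closed to backside attack, so the vinyl group enters at C2 with inversion (sets C1 of the target) while the C3–O bond and its configuration (C15) are untouched.

Step 3
Reactants: 4
Product: 5 (3S,4R)-3-(iodomethyl)-4,8-dimethylnona-1,7-dien-4-ol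
Conditions: I2, PPh3, imidazole, CH2Cl2, 0 °C → rt
Reagents that add atoms: iodine, II
Why: Appel iodination; only the primary hydroxyl gives an alkoxyphosphonium ion that iodide can displace, and the tertiary alcohol does not react under these neutral conditions.

Step 4
Reactants: 5
Product: 6 triethyl{[(3S,4R)-3-(iodomethyl)-4,8-dimethylnona-1,7-dien-4-yl]oxy}silane
Conditions: Et3SiOSO2CF3, 2,6-lutidine, CH2Cl2, −78 → 0 °C
Reagents that add atoms: triethylsilyl trifluoromethanesulfonate, CC[Si](CC)(CC)OS(=O)(=O)C(F)(F)F
Why: Silyl triflate silylation of a tertiary alcohol; the hindered triethylsilyl ether blocks γ-lactone formation later and is still removable by fluoride at the end.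

Step 5
Reactants: 7 3-[(4-methoxyphenyl)methoxy]propan-1-ol
Product: 8 1-[(3-iodopropoxy)methyl]-4-methoxybenzene
Conditions: I2, PPh3, imidazole, CH2Cl2, 0 °C → rt
Reagents that add atoms: iodine, II
Why: Appel iodination of an unhindered primary alcohol; the p-methoxybenzyl ether is stable to these conditions.

Step 6
Reactants: 9 triethyl phosphonoacetate; 8
Product: 10 ethyl 2-(diethoxyphosphoryl)-5-[(4-methoxyphenyl)methoxy]pentanoate (racemic)
Conditions: NaH, DMF, 0 °C; then 8, 60 °C
Reagents that add atoms: none
Why: C-alkylation of the stabilised phosphonoacetate anion with a primary iodide, a malonate-type alkylation; the new stereocentre is destroyed in step 9.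

Step 7
Reactants: 11 2-(2-bromoethyl)-1,3-dioxolane; 12 propyne
Product: 16 2-[(3Z)-4-iodo-3-methylbut-3-en-1-yl]-1,3-dioxolane, via Grignard reagent 13 (not isolated), via alkylcopper 14 (not isolated), via alkenylcopper 15 (not isolated)
Conditions: Mg, THF, 25 °C; CuBr·SMe2, Et2O/Me2S, −45 °C; propyne, −25 °C; I2, −60 → 0 °C
Reagents that add atoms: iodine, II
Why: Carbocupration of a terminal alkyne; the alkyl group and copper add syn with copper on the terminal carbon, so the new chain is cis to copper, and iodinolysis with retention gives the Z iodide (C3=C4 of the target).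

Step 8
Reactants: 16
Product: 17 (4Z)-5-iodo-4-methylpent-4-enal
Conditions: 1 M HCl, THF, 40 °C
Reagents that add atoms: water, O
Why: Acid hydrolysis of a dioxolane; the alkenyl iodide tolerates dilute aqueous acid, and no silyl ether is present at this stage.

Step 9
Reactants: 17; 10
Product: 18 ethyl (2E,6Z)-7-iodo-2-{3-[(4-methoxyphenyl)methoxy]propyl}-6-methylhepta-2,6-dienoate
Conditions: NaH, THF, 0 °C; then 17, 0 °C → rt
Reagents that add atoms: none
Why: Horner–Wadsworth–Emmons olefination; reversible addition and elimination through the less crowded oxaphosphetane should favour the E enoate, which puts C6 cis to C9 and trans to the ester carbon (the future CH2OH); any Z isomer is removed after step 10.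

Step 10
Reactants: 18
Product: 19 (2E,6Z)-7-iodo-2-{3-[(4-methoxyphenyl)methoxy]propyl}-6-methylhepta-2,6-dien-1-ol
Conditions: i-Bu2AlH (2.2 equiv), CH2Cl2, −78 °C; aq. sodium potassium tartrate
Reagents that add atoms: none
Why: 1,2-Reduction of an α,β-unsaturated ester by an aluminium hydride; the alkenyl iodide and the benzyl-type ether are inert at −78 °C and the alkene geometry is not affected.

Step 11
Reactants: 19
Product: 20 tert-butyl{[(2E,6Z)-7-iodo-2-{3-[(4-methoxyphenyl)methoxy]propyl}-6-methylhepta-2,6-dien-1-yl]oxy}dimethylsilane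
Conditions: t-BuMe2SiCl, imidazole, DMF, rt
Reagents that add atoms: tert-butyldimethylsilyl chloride, CC(C)(C)[Si](C)(C)Cl
Why: Standard silylation of a primary allylic alcohol; the silyl ether survives organozinc, borane, oxidant and enolate chemistry and leaves with fluoride together with the C15 silyl group.

Step 12
Reactants: 6; 20
Product: 23 (6R,7S,9Z,13E)-14-{[(tert-butyldimethylsilyl)oxy]methyl}-7-ethenyl-17-[(4-methoxyphenyl)methoxy]-2,6,10-trimethyl-6-[(triethylsilyl)oxy]heptadeca-2,9,13-triene, via alkyllithium 21 (not isolated), via alkylzinc chloride 22 (not isolated)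
Conditions: 6, t-BuLi (2.1 equiv), Et2O, −78 °C; ZnCl2 (THF), −78 °C → rt; then 20, Pd(PPh3)4 (5 mol %), THF, rt
Reagents that add atoms: none
Why: Negishi sp3–sp2 coupling; iodine–lithium exchange of the primary iodide and transmetalation to zinc give a reagent that couples with the alkenyl iodide with retention of the Z geometry, forming C2–C3; immediate transmetalation to zinc limits silyl migration in the γ-silyloxy alkyllithium.

Step 13
Reactants: 23
Product: 25 (3S,5Z,9E)-10-{[(tert-butyldimethylsilyl)oxy]methyl}-13-[(4-methoxyphenyl)methoxy]-6-methyl-3-{(2R)-6-methyl-2-[(triethylsilyl)oxy]hept-5-en-2-yl}trideca-5,9-dien-1-ol, via B-alkyl-9-BBN adduct 24 (not isolated)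
Conditions: 9-BBN (1.5 equiv), THF, 0 °C → rt; then NaOH, H2O2, 0 °C → rt
Reagents that add atoms: hydrogen peroxide, OO
Why: Anti-Markovnikov hydroboration–oxidation; 9-BBN adds to the one monosubstituted alkene far faster than to the three trisubstituted alkenes, and oxidation with retention gives the primary alcohol of the future acetic acid arm.

Step 14
Reactants: 25
Product: 27 (3S,5Z,9E)-10-{[(tert-butyldimethylsilyl)oxy]methyl}-13-[(4-methoxyphenyl)methoxy]-6-methyl-3-{(2R)-6-methyl-2-[(triethylsilyl)oxy]hept-5-en-2-yl}trideca-5,9-dienoic acid, via aldehyde 26 (not isolated)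
Conditions: TEMPO (0.2 equiv), PhI(OAc)2 (2.5 equiv), MeCN/pH 7 buffer (1:1), rt
Reagents that add atoms: water, O
Why: Oxoammonium-catalysed oxidation of a primary alcohol through the aldehyde hydrate to the acid; the buffered medium spares the alkenes, both silyl ethers and the p-methoxybenzyl ether.

Step 15
Reactants: 27
Product: 28 (3S,5Z,9E)-10-{[(tert-butyldimethylsilyl)oxy]methyl}-13-hydroxy-6-methyl-3-{(2R)-6-methyl-2-[(triethylsilyl)oxy]hept-5-en-2-yl}trideca-5,9-dienoic acid
Conditions: DDQ (1.3 equiv), CH2Cl2/pH 7 buffer (10:1), 0 °C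
Reagents that add atoms: none
Why: Oxidative cleavage of a p-methoxybenzyl ether by hydride abstraction and hydrolysis of the oxocarbenium ion; silyl ethers, isolated alkenes and the carboxylic acid do not react.

Step 16
Reactants: 28
Product: 29 (3S,5Z,9E)-10-{[(tert-butyldimethylsilyl)oxy]methyl}-6-methyl-3-{(2R)-6-methyl-2-[(triethylsilyl)oxy]hept-5-en-2-yl}-13-oxotrideca-5,9-dienoic acid
Conditions: Dess–Martin periodinane (1.3 equiv), NaHCO3, CH2Cl2, 0 °C → rt
Reagents that add atoms: none
Why: Dess–Martin oxidation of the primary alcohol to the C11 aldehyde under buffered, non-acidic conditions that tolerate the free acid and the tertiary silyl ether.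

Step 17
Reactants: 29; 30 isopropenylmagnesium bromide
Product: 31 (3S,5Z,9E,13RS)-10-{[(tert-butyldimethylsilyl)oxy]methyl}-13-hydroxy-6,14-dimethyl-3-{(2R)-6-methyl-2-[(triethylsilyl)oxy]hept-5-en-2-yl}pentadeca-5,9,14-trienoic acid
Conditions: CH2=C(CH3)MgBr (3.5 equiv), THF, −78 → −30 °C; aq. NH4Cl, pH 4
Reagents that add atoms: none
Why: Grignard addition to an aldehyde; the first equivalent converts the acid into its unreactive magnesium carboxylate and the next adds to C11, forming C11–C12 without facial control, which is acceptable because both C11 epimers converge in steps 19 and 20.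

Step 18
Reactants: 31
Product: 33 (4S,6Z,10E,14RS)-11-{[(tert-butyldimethylsilyl)oxy]methyl}-7-methyl-4-{(2R)-6-methyl-2-[(triethylsilyl)oxy]hept-5-en-2-yl}-14-(prop-1-en-2-yl)-1-oxacyclotetradeca-6,10-dien-2-one, via mixed anhydride 32 (not isolated)
Conditions: 2,4,6-Cl3C6H2COCl, Et3N, THF, rt; then slow addition to DMAP, toluene, 80 °C (ca. 1 mM)
Reagents that add atoms: none
Why: Yamaguchi macrolactonisation; the acid is activated as the mixed anhydride and acyl transfer through the acylpyridinium ion to the secondary allylic hydroxyl closes the 14-membered lactone at high dilution; the silylated C15 oxygen cannot compete.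

Step 19
Reactants: 33
Product: 36 (1RS,3E,7E,11Z,14S)-7-{[(tert-butyldimethylsilyl)oxy]methyl}-3,11-dimethyl-14-{(2R)-6-methyl-2-[(triethylsilyl)oxy]hept-5-en-2-yl}cyclotetradeca-3,7,11-triene-1-carboxylic acid, via silyl ketene acetal 34 (not isolated), via trimethylsilyl ester 35 (not isolated)
Conditions: Me3SiCl/Et3N, then KN(SiMe3)2 (2 equiv), THF, −78 °C → rt; toluene, 105 °C; aq. citric acid, rt
Reagents that add atoms: none
Why: KN(SiMe3)2 removes a proton from C14, the only position α to the lactone carbonyl, and Me3SiCl present in the flask traps the enolate as silyl ketene acetal 34; on heating, a concerted suprafacial [3,3] shift forms C13–C14, breaks C11–O and moves the π bond to C11=C12, giving silyl ester 35, which the work-up hydrolyses to 36. The closest known reaction type is the Ireland–Claisen rearrangement of macrolactone silyl ketene acetals that carry an alkenyl group on the carbinol carbon and give cycloalkene carboxylic acids of unchanged ring size. The carbocycle is closed by a ring switch, not by an end-to-end cyclisation: the six-atom pericyclic array is bridged across its 1,4-positions (C11 and C14) by the ten-carbon chain C10–C1, so the new σ bond forms inside an existing 14-membered ring. The only new stereocentre is the carboxyl-bearing carbon; it is not controlled (ketene acetal geometry and C11 configuration decide it) and is erased in step 20. The selectivity that matters is the E geometry of C11=C12, which follows from a chair transition state with C10 pseudo-equatorial on C11, away from the 1,3-diaxial contact with the silyloxy-bearing carbon that an axial C10 would suffer. The ten-atom bridge is long enough to span the chair without forcing a boat. C1 and C15 are not enolisable and have no β-leaving group, so they pass through unchanged.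

Step 20
Reactants: 36
Product: 38 triethyl({(2R)-2-[(1R,3Z,7E,11E)-8-{[(tert-butyldimethylsilyl)oxy]methyl}-4,12-dimethylcyclotetradeca-3,7,11-trien-1-yl]-6-methylhept-5-en-2-yl}oxy)silane, via thiohydroxamate ester 37 (not isolated)
Conditions: N-hydroxypyridine-2-thione, DCC, DMAP (cat.), CH2Cl2, rt, dark; then t-BuSH (10 equiv), hν (tungsten lamp), 15 °C
Reagents that add atoms: none
Why: Barton reductive decarboxylation; light cleaves the N–O bond, the acyloxy radical loses CO2 and the secondary C14 radical takes hydrogen from the thiol faster than it can attack a ring alkene (only 3- and 4-membered closures are in reach), which removes the foreign carbon and the C14 centre.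

Step 21
Reactants: 38
Product: 39 (2R)-2-[(1R,3Z,7E,11E)-8-(hydroxymethyl)-4,12-dimethylcyclotetradeca-3,7,11-trien-1-yl]-6-methylhept-5-en-2-ol
Conditions: Bu4NF (6 equiv), THF, rt → 45 °C
Reagents that add atoms: none
Why: Fluoride-induced cleavage of both silyl ethers; the conditions are neither acidic nor oxidising, so the tertiary alcohol, the allylic alcohol and the three alkene geometries are preserved.

## Compound list

1 | nerol, (2Z)-3,7-dimethylocta-2,6-dien-1-ol | CC(C)=CCC/C(C)=C\CO | starting material
2 | [(2S,3R)-3-methyl-3-(4-methylpent-3-en-1-yl)oxiran-2-yl]methanol | CC(C)=CCC[C@@]1(C)O[C@H]1CO | intermediate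
3 | vinylmagnesium bromide | C=C[Mg]Br | starting material
4 | (2R,3R)-2-ethenyl-3,7-dimethyloct-6-ene-1,3-diol | CC(C)=CCC[C@@](C)(O)[C@H](C=C)CO | intermediate
5 | (3S,4R)-3-(iodomethyl)-4,8-dimethylnona-1,7-dien-4-ol | CC(C)=CCC[C@@](C)(O)[C@H](C=C)CI | intermediate
6 | triethyl{[(3S,4R)-3-(iodomethyl)-4,8-dimethylnona-1,7-dien-4-yl]oxy}silane | CC(C)=CCC[C@@](C)(O[Si](CC)(CC)CC)[C@H](C=C)CI | intermediate
7 | 3-[(4-methoxyphenyl)methoxy]propan-1-ol | COc1ccc(COCCCO)cc1 | starting material
8 | 1-[(3-iodopropoxy)methyl]-4-methoxybenzene | COc1ccc(COCCCI)cc1 | intermediate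
9 | triethyl phosphonoacetate, ethyl 2-(diethoxyphosphoryl)acetate | CCOC(=O)CP(=O)(OCC)OCC | starting material
10 | ethyl 2-(diethoxyphosphoryl)-5-[(4-methoxyphenyl)methoxy]pentanoate (racemic) | CCOC(=O)C(CCCOCc1ccc(OC)cc1)P(=O)(OCC)OCC | intermediate
11 | 2-(2-bromoethyl)-1,3-dioxolane | BrCCC1OCCO1 | starting material
12 | propyne | CC#C | starting material
13 | [2-(1,3-dioxolan-2-yl)ethyl]magnesium bromide | Br[Mg]CCC1OCCO1 | intermediate
14 | [2-(1,3-dioxolan-2-yl)ethyl]copper (as its MgBr2/Me2S complex) | [Cu]CCC1OCCO1 | intermediate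
15 | [(1Z)-4-(1,3-dioxolan-2-yl)-2-methylbut-1-en-1-yl]copper | C/C(CCC1OCCO1)=C/[Cu] | intermediate
16 | 2-[(3Z)-4-iodo-3-methylbut-3-en-1-yl]-1,3-dioxolane | C/C(CCC1OCCO1)=C/I | intermediate
17 | (4Z)-5-iodo-4-methylpent-4-enal | C/C(CCC=O)=C/I | intermediate
18 | ethyl (2E,6Z)-7-iodo-2-{3-[(4-methoxyphenyl)methoxy]propyl}-6-methylhepta-2,6-dienoate | CCOC(=O)/C(CCCOCc1ccc(OC)cc1)=C/CC/C(C)=C\I | intermediate
19 | (2E,6Z)-7-iodo-2-{3-[(4-methoxyphenyl)methoxy]propyl}-6-methylhepta-2,6-dien-1-ol | OC/C(CCCOCc1ccc(OC)cc1)=C/CC/C(C)=C\I | intermediate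
20 | tert-butyl{[(2E,6Z)-7-iodo-2-{3-[(4-methoxyphenyl)methoxy]propyl}-6-methylhepta-2,6-dien-1-yl]oxy}dimethylsilane | CC(C)(C)[Si](C)(C)OC/C(CCCOCc1ccc(OC)cc1)=C/CC/C(C)=C\I | intermediate
21 | {(2S,3R)-2-ethenyl-3,7-dimethyl-3-[(triethylsilyl)oxy]oct-6-en-1-yl}lithium | CC(C)=CCC[C@@](C)(O[Si](CC)(CC)CC)[C@H](C=C)C[Li] | intermediate
22 | chlorido{(2S,3R)-2-ethenyl-3,7-dimethyl-3-[(triethylsilyl)oxy]oct-6-en-1-yl}zinc | CC(C)=CCC[C@@](C)(O[Si](CC)(CC)CC)[C@H](C=C)C[Zn]Cl | intermediate
23 | (6R,7S,9Z,13E)-14-{[(tert-butyldimethylsilyl)oxy]methyl}-7-ethenyl-17-[(4-methoxyphenyl)methoxy]-2,6,10-trimethyl-6-[(triethylsilyl)oxy]heptadeca-2,9,13-triene | CC(C)=CCC[C@@](C)(O[Si](CC)(CC)CC)[C@H](C=C)C/C=C(/C)CC/C=C(/CO[Si](C)(C)C(C)(C)C)CCCOCc1ccc(OC)cc1 | intermediate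
24 | 9-[(3R,5Z,9E)-10-{[(tert-butyldimethylsilyl)oxy]methyl}-13-[(4-methoxyphenyl)methoxy]-6-methyl-3-{(2R)-6-methyl-2-[(triethylsilyl)oxy]hept-5-en-2-yl}trideca-5,9-dien-1-yl]-9-borabicyclo[3.3.1]nonane | CC(C)=CCC[C@@](C)(O[Si](CC)(CC)CC)[C@H](CCB1C2CCCC1CCC2)C/C=C(/C)CC/C=C(/CO[Si](C)(C)C(C)(C)C)CCCOCc1ccc(OC)cc1 | intermediate
25 | (3S,5Z,9E)-10-{[(tert-butyldimethylsilyl)oxy]methyl}-13-[(4-methoxyphenyl)methoxy]-6-methyl-3-{(2R)-6-methyl-2-[(triethylsilyl)oxy]hept-5-en-2-yl}trideca-5,9-dien-1-ol | CC(C)=CCC[C@@](C)(O[Si](CC)(CC)CC)[C@H](CCO)C/C=C(/C)CC/C=C(/CO[Si](C)(C)C(C)(C)C)CCCOCc1ccc(OC)cc1 | intermediate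
26 | (3S,5Z,9E)-10-{[(tert-butyldimethylsilyl)oxy]methyl}-13-[(4-methoxyphenyl)methoxy]-6-methyl-3-{(2R)-6-methyl-2-[(triethylsilyl)oxy]hept-5-en-2-yl}trideca-5,9-dienal | CC(C)=CCC[C@@](C)(O[Si](CC)(CC)CC)[C@H](CC=O)C/C=C(/C)CC/C=C(/CO[Si](C)(C)C(C)(C)C)CCCOCc1ccc(OC)cc1 | intermediate
27 | (3S,5Z,9E)-10-{[(tert-butyldimethylsilyl)oxy]methyl}-13-[(4-methoxyphenyl)methoxy]-6-methyl-3-{(2R)-6-methyl-2-[(triethylsilyl)oxy]hept-5-en-2-yl}trideca-5,9-dienoic acid | CC(C)=CCC[C@@](C)(O[Si](CC)(CC)CC)[C@H](CC(=O)O)C/C=C(/C)CC/C=C(/CO[Si](C)(C)C(C)(C)C)CCCOCc1ccc(OC)cc1 | intermediate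
28 | (3S,5Z,9E)-10-{[(tert-butyldimethylsilyl)oxy]methyl}-13-hydroxy-6-methyl-3-{(2R)-6-methyl-2-[(triethylsilyl)oxy]hept-5-en-2-yl}trideca-5,9-dienoic acid | CC(C)=CCC[C@@](C)(O[Si](CC)(CC)CC)[C@H](CC(=O)O)C/C=C(/C)CC/C=C(/CO[Si](C)(C)C(C)(C)C)CCCO | intermediate
29 | (3S,5Z,9E)-10-{[(tert-butyldimethylsilyl)oxy]methyl}-6-methyl-3-{(2R)-6-methyl-2-[(triethylsilyl)oxy]hept-5-en-2-yl}-13-oxotrideca-5,9-dienoic acid | CC(C)=CCC[C@@](C)(O[Si](CC)(CC)CC)[C@H](CC(=O)O)C/C=C(/C)CC/C=C(/CO[Si](C)(C)C(C)(C)C)CCC=O | intermediate
30 | isopropenylmagnesium bromide | CC(=C)[Mg]Br | starting material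
31 | (3S,5Z,9E,13RS)-10-{[(tert-butyldimethylsilyl)oxy]methyl}-13-hydroxy-6,14-dimethyl-3-{(2R)-6-methyl-2-[(triethylsilyl)oxy]hept-5-en-2-yl}pentadeca-5,9,14-trienoic acid | CC(C)=CCC[C@@](C)(O[Si](CC)(CC)CC)[C@H](CC(=O)O)C/C=C(/C)CC/C=C(/CO[Si](C)(C)C(C)(C)C)CCC(O)C(C)=C | intermediate
32 | mixed anhydride of 31 with 2,4,6-trichlorobenzoic acid | CC(C)=CCC[C@@](C)(O[Si](CC)(CC)CC)[C@H](CC(=O)OC(=O)c1c(Cl)cc(Cl)cc1Cl)C/C=C(/C)CC/C=C(/CO[Si](C)(C)C(C)(C)C)CCC(O)C(C)=C | intermediate
33 | (4S,6Z,10E,14RS)-11-{[(tert-butyldimethylsilyl)oxy]methyl}-7-methyl-4-{(2R)-6-methyl-2-[(triethylsilyl)oxy]hept-5-en-2-yl}-14-(prop-1-en-2-yl)-1-oxacyclotetradeca-6,10-dien-2-one | CC(C)=CCC[C@@](C)(O[Si](CC)(CC)CC)[C@H]1C/C=C(/C)CC/C=C(/CO[Si](C)(C)C(C)(C)C)CCC(C(C)=C)OC(=O)C1 | intermediate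
34 | (4S,6Z,10E,14RS)-11-{[(tert-butyldimethylsilyl)oxy]methyl}-7-methyl-4-{(2R)-6-methyl-2-[(triethylsilyl)oxy]hept-5-en-2-yl}-14-(prop-1-en-2-yl)-2-[(trimethylsilyl)oxy]-1-oxacyclotetradeca-2,6,10-triene | CC(C)=CCC[C@@](C)(O[Si](CC)(CC)CC)[C@H]1C/C=C(/C)CC/C=C(/CO[Si](C)(C)C(C)(C)C)CCC(C(C)=C)OC(O[Si](C)(C)C)=C1 | intermediate
35 | trimethylsilyl (1RS,3E,7E,11Z,14S)-7-{[(tert-butyldimethylsilyl)oxy]methyl}-3,11-dimethyl-14-{(2R)-6-methyl-2-[(triethylsilyl)oxy]hept-5-en-2-yl}cyclotetradeca-3,7,11-triene-1-carboxylate | CC(C)=CCC[C@@](C)(O[Si](CC)(CC)CC)[C@H]1C/C=C(/C)CC/C=C(/CO[Si](C)(C)C(C)(C)C)CC/C=C(\C)CC1C(=O)O[Si](C)(C)C | intermediate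
36 | (1RS,3E,7E,11Z,14S)-7-{[(tert-butyldimethylsilyl)oxy]methyl}-3,11-dimethyl-14-{(2R)-6-methyl-2-[(triethylsilyl)oxy]hept-5-en-2-yl}cyclotetradeca-3,7,11-triene-1-carboxylic acid | CC(C)=CCC[C@@](C)(O[Si](CC)(CC)CC)[C@H]1C/C=C(/C)CC/C=C(/CO[Si](C)(C)C(C)(C)C)CC/C=C(\C)CC1C(=O)O | intermediate
37 | 2-sulfanylidenepyridin-1(2H)-yl ester of 36 | CC(C)=CCC[C@@](C)(O[Si](CC)(CC)CC)[C@H]1C/C=C(/C)CC/C=C(/CO[Si](C)(C)C(C)(C)C)CC/C=C(\C)CC1C(=O)ON2C=CC=CC2=S | intermediate
38 | triethyl({(2R)-2-[(1R,3Z,7E,11E)-8-{[(tert-butyldimethylsilyl)oxy]methyl}-4,12-dimethylcyclotetradeca-3,7,11-trien-1-yl]-6-methylhept-5-en-2-yl}oxy)silane | CC(C)=CCC[C@@](C)(O[Si](CC)(CC)CC)[C@H]1C/C=C(/C)CC/C=C(/CO[Si](C)(C)C(C)(C)C)CC/C=C(\C)CC1 | intermediate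
39 | (2R)-2-[(1R,3Z,7E,11E)-8-(hydroxymethyl)-4,12-dimethylcyclotetradeca-3,7,11-trien-1-yl]-6-methylhept-5-en-2-ol | CC(C)=CCC[C@@](C)(O)[C@H]1C/C=C(/C)CC/C=C(/CO)CC/C=C(\C)CC1 | target

## Step count and risk

Total: 21 steps. Longest linear sequence: 15 steps (steps 7–21, from 11 and 12).

**Step 19 (key step).** The bridged chair may be too strained for the rearrangement to proceed below the temperature at which the ketene acetal decomposes, or a boat pathway may erode the E geometry at C11=C12. The fallback closes the same C13–C14 bond by a polar route with the alkene geometry fixed beforehand. It sets out from 29 and returns at 36. Esterification of 29 with Me3SiCHN2 gives the methyl ester of 29 F1. A Wittig reaction with 2-(triphenylphosphoranylidene)propanal gives the (E)-enal F2, whose aldehyde carbon is C13. NaBH4/CeCl3 reduces the enal alone to the allylic alcohol F3, and CBr4/PPh3 gives the allylic bromide F4. KN(SiMe3)2 at high dilution forms the ester enolate at C14, which displaces the bromide to give the cyclic methyl ester F5. Me3SnOH then frees acid 36.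

**Step 12.** After the iodine–lithium exchange the γ-silyloxy alkyllithium may suffer silyl migration from oxygen to carbon, or the β-branched alkylzinc may transmetalate slowly so that reduction and homocoupling take over. The fallback avoids the organolithium altogether. It sets out from 6 and returns at 23. Direct insertion of activated zinc (Zn, LiCl, THF, 40 °C) gives the alkylzinc iodide F6, which is coupled with 20 under Pd(OAc)2 and 2-dicyclohexylphosphino-2′,6′-dimethoxybiphenyl.

**Step 9.** The E preference of the olefination may be eroded, because an α-branched phosphonate anion meets an unbranched aldehyde and equilibration of the adducts may be incomplete. The fallback replaces the phosphonate by a stabilised phosphorane. It sets out from 8 and 17 and returns at 18. Ethyl (triphenylphosphoranylidene)acetate is alkylated with 8 to the phosphonium iodide F7, aqueous NaOH gives the phosphorane F8, and its Wittig reaction with 17 in warm toluene gives 18.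

**Step 17.** The addition may stall because the magnesium carboxylate formed first aggregates, and enolisation of the aldehyde by the basic reagent may compete. The fallback masks the acid. It sets out from 29 and returns at 31. Me3SiCHN2 gives the methyl ester of 29 F1 (the compound already used in the fallback for step 19), 30 adds to its aldehyde at −78 °C to give the hydroxy methyl ester F9, and Me3SnOH frees 31.

**Step 20.** Thiyl radicals may add reversibly to the C3=C4 alkene and isomerise it from Z to E, the C14 radical may attack a ring alkene before it is reduced, and acylation of the hindered acid may be slow. The fallback uses a redox-active ester and a nickel hydride source in place of the thiol chain. It sets out from 36 and returns at 38. N-Hydroxyphthalimide and N,N′-diisopropylcarbodiimide give the N-acyloxyphthalimide F10, which is reduced with NiCl2·6H2O, 4,4′-di-tert-butyl-2,2′-bipyridine, Zn and PhSiH3.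

## Further compounds

F1 | step 19 | methyl (3S,5Z,9E)-10-{[(tert-butyldimethylsilyl)oxy]methyl}-6-methyl-3-{(2R)-6-methyl-2-[(triethylsilyl)oxy]hept-5-en-2-yl}-13-oxotrideca-5,9-dienoate | CC(C)=CCC[C@@](C)(O[Si](CC)(CC)CC)[C@H](CC(=O)OC)C/C=C(/C)CC/C=C(/CO[Si](C)(C)C(C)(C)C)CCC=O
F2 | step 19 | methyl (3S,5Z,9E,13E)-10-{[(tert-butyldimethylsilyl)oxy]methyl}-6,14-dimethyl-3-{(2R)-6-methyl-2-[(triethylsilyl)oxy]hept-5-en-2-yl}-15-oxopentadeca-5,9,13-trienoate | CC(C)=CCC[C@@](C)(O[Si](CC)(CC)CC)[C@H](CC(=O)OC)C/C=C(/C)CC/C=C(/CO[Si](C)(C)C(C)(C)C)CC/C=C(\C)C=O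
F3 | step 19 | methyl (3S,5Z,9E,13E)-10-{[(tert-butyldimethylsilyl)oxy]methyl}-15-hydroxy-6,14-dimethyl-3-{(2R)-6-methyl-2-[(triethylsilyl)oxy]hept-5-en-2-yl}pentadeca-5,9,13-trienoate | CC(C)=CCC[C@@](C)(O[Si](CC)(CC)CC)[C@H](CC(=O)OC)C/C=C(/C)CC/C=C(/CO[Si](C)(C)C(C)(C)C)CC/C=C(\C)CO
F4 | step 19 | methyl (3S,5Z,9E,13E)-15-bromo-10-{[(tert-butyldimethylsilyl)oxy]methyl}-6,14-dimethyl-3-{(2R)-6-methyl-2-[(triethylsilyl)oxy]hept-5-en-2-yl}pentadeca-5,9,13-trienoate | CC(C)=CCC[C@@](C)(O[Si](CC)(CC)CC)[C@H](CC(=O)OC)C/C=C(/C)CC/C=C(/CO[Si](C)(C)C(C)(C)C)CC/C=C(\C)CBr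
F5 | step 19 | methyl (1RS,3E,7E,11Z,14S)-7-{[(tert-butyldimethylsilyl)oxy]methyl}-3,11-dimethyl-14-{(2R)-6-methyl-2-[(triethylsilyl)oxy]hept-5-en-2-yl}cyclotetradeca-3,7,11-triene-1-carboxylate | CC(C)=CCC[C@@](C)(O[Si](CC)(CC)CC)[C@H]1C/C=C(/C)CC/C=C(/CO[Si](C)(C)C(C)(C)C)CC/C=C(\C)CC1C(=O)OC
F6 | step 12 | iodido{(2S,3R)-2-ethenyl-3,7-dimethyl-3-[(triethylsilyl)oxy]oct-6-en-1-yl}zinc | CC(C)=CCC[C@@](C)(O[Si](CC)(CC)CC)[C@H](C=C)C[Zn]I
F7 | step 9 | {1-ethoxy-5-[(4-methoxyphenyl)methoxy]-1-oxopentan-2-yl}triphenylphosphonium iodide | CCOC(=O)C(CCCOCc1ccc(OC)cc1)[P+](c1ccccc1)(c1ccccc1)c1ccccc1.[I-]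
F8 | step 9 | ethyl 5-[(4-methoxyphenyl)methoxy]-2-(triphenylphosphoranylidene)pentanoate | CCOC(=O)C(CCCOCc1ccc(OC)cc1)=P(c1ccccc1)(c1ccccc1)c1ccccc1
F9 | step 17 | methyl (3S,5Z,9E,13RS)-10-{[(tert-butyldimethylsilyl)oxy]methyl}-13-hydroxy-6,14-dimethyl-3-{(2R)-6-methyl-2-[(triethylsilyl)oxy]hept-5-en-2-yl}pentadeca-5,9,14-trienoate | CC(C)=CCC[C@@](C)(O[Si](CC)(CC)CC)[C@H](CC(=O)OC)C/C=C(/C)CC/C=C(/CO[Si](C)(C)C(C)(C)C)CCC(O)C(C)=C
F10 | step 20 | 1,3-dioxoisoindolin-2-yl ester of 36 | CC(C)=CCC[C@@](C)(O[Si](CC)(CC)CC)[C@H]1C/C=C(/C)CC/C=C(/CO[Si](C)(C)C(C)(C)C)CC/C=C(\C)CC1C(=O)ON2C(=O)c3ccccc3C2=O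
A1 | alternative 1 | open-chain C6 iodide with a phenylsulfinyl group on C7 and an exocyclic methylene on C8, C15 triethylsilyl ether | CC(C)=CCC[C@@](C)(O[Si](CC)(CC)CC)[C@@H](C/C=C(/C)CCI)CC/C(C)=C/CCC(=C)CS(=O)c1ccccc1
A2 | alternative 1 | C15 triethylsilyl ether of the target | CC(C)=CCC[C@@](C)(O[Si](CC)(CC)CC)[C@H]1C/C=C(/C)CC/C=C(/CO)CC/C=C(\C)CC1
A3 | alternative 2 | open-chain C14 phenyl sulfone with the C1–C15 epoxide and the C8 CH2O tert-butyldimethylsilyl ether | CC(C)=CCC[C@@]1(C)O[C@H]1C/C=C(/C)CC/C=C(/CO[Si](C)(C)C(C)(C)C)CC/C=C(\C)CCS(=O)(=O)c1ccccc1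
A4 | alternative 2 | 14-membered ring with a C14 phenylsulfonyl group and free C15 alcohol | CC(C)=CCC[C@@](C)(O)[C@H]1C/C=C(/C)CC/C=C(/CO[Si](C)(C)C(C)(C)C)CC/C=C(\C)CC1S(=O)(=O)c1ccccc1
A5 | alternative 3 | open-chain C1 vinyl compound with an (E)-alkenyl iodide at C12, bis-silyl ether | CC(C)=CCC[C@@](C)(O[Si](CC)(CC)CC)[C@H](C=C)C/C=C(/C)CC/C=C(/CO[Si](C)(C)C(C)(C)C)CC/C=C(\C)I
A6 | alternative 3 | bis-silyl ether of the target (same structure as 38) | CC(C)=CCC[C@@](C)(O[Si](CC)(CC)CC)[C@H]1C/C=C(/C)CC/C=C(/CO[Si](C)(C)C(C)(C)C)CC/C=C(\C)CC1
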